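**Retrosynthetic overview**

- The hydroperoxide and the 4E alkene come last, from a Schenck ene reaction of singlet oxygen on the skipped (2Z)-diene side chain; the primary acetate is installed just before.
- Ring B (the cyclopentenone) is closed by ring-closing metathesis of a dienone whose C1'/C5' centres come from an Ireland–Claisen rearrangement of a crotyl ester, steered by C2 of ring A.
- The side chain is built on the C4 handle: convex-face hydroboration sets C4, then a Z-selective Wittig reaction on a methyl ketone gives the trisubstituted alkene.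
- Ring A is made first by a palladium-catalysed trimethylenemethane (3+2) cycloaddition to 5,6-dihydro-2H-pyran-2-one, forming C2–C3 and C1–C5. The enabling feature is that C3–C4–C5 plus the exocyclic side-chain carbon is an isobutene unit, while the cis-disposed CH2O carbon on C1 and the C1'–C2' arm on C2 can be tied through an oxygen on C2' into a six-membered lactone whose α,β-alkene is C1=C2.
- Ring order: ring A with the temporary lactone ring (step 1), lactone ring opened (step 9), ring B (step 16).

Key step: step 1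

Remark on locants and one assumption: ring A is C1 (carbinol carbon), C2 (bears ring B), C3, C4 (bears the side chain), C5; ring B is C1' (on C2), C2' (C=O), C3', C4', C5' (bears CH3); the side chain is C2''–C6''. The ligand antipode that gives (4aS,7aS)-3 is assumed to be identified in one screening run.

**Route**

Step 1
Reactants: 1 5,6-dihydro-2H-pyran-2-one; 2 2-[(trimethylsilyl)methyl]prop-2-en-1-yl acetate
Product: 3 (4aS,7aS)-6-methylidenehexahydrocyclopenta[c]pyran-1(3H)-one
Conditions: Pd(dba)2 (dba = dibenzylideneacetone, C17H14O; 5 mol %), (S)-BINOL-derived phosphoramidite of (2R,5R)-2,5-di(naphthalen-2-yl)pyrrolidine (10 mol %), toluene, 45 °C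
Reagents that add atoms: none
Why: Zerovalent palladium ionises 2 to a π-allylpalladium cation whose acetate removes the silyl group, giving the zwitterionic trimethylenemethane–palladium complex; its nucleophilic CH2 adds to the β-carbon of 1 (bond C2–C3) and the lactone enolate then attacks the π-allyl terminus (bond C1–C5), i.e. a palladium-catalysed trimethylenemethane (3+2) cycloaddition. The closest known reaction type is this cycloaddition with α,β-unsaturated esters, lactones and ketones under chiral phosphoramidite ligands. Ring A closes by a stepwise Michael addition/intramolecular allylic alkylation, suprafacially on the Z-alkene held in the six-membered lactone, so the ring fusion can only be cis. The new stereocentres C1 and C2 are thus fixed relative to each other by the lactone ring, and their absolute sense should be set in the conjugate-addition step by the chiral pocket of the ligand. The step needs enantioface selectivity only, because 1 is achiral and attack can only occur at the β-carbon; conjugate addition should win over proton transfer because the lactone is unhindered and carries no acidic C–H.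

Step 2
Reactants: 3 (4aS,7aS)-6-methylidenehexahydrocyclopenta[c]pyran-1(3H)-one
Product: 5 (4aS,6S,7aS)-6-(hydroxymethyl)hexahydrocyclopenta[c]pyran-1(3H)-one, via B-alkyl-9-borabicyclononane 4 (not isolated)
Conditions: 9-borabicyclo[3.3.1]nonane (9-BBN), THF, 0 °C to rt; then NaBO3·4H2O, THF/H2O, rt
Reagents that add atoms: sodium perborate, [Na+].[O-]OB=O
Why: Anti-Markovnikov hydroboration–oxidation: the bulky borane should add to the exocyclic alkene from the convex face of the cis-fused bicycle (the face of the two ring-fusion hydrogens), so the new C4–H is syn to them and the CH2OH ends up cis to the lactone ring, which sets C4; the lactone tolerates 9-BBN and the near-neutral perborate work-up.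

Step 3
Reactants: 5 (4aS,6S,7aS)-6-(hydroxymethyl)hexahydrocyclopenta[c]pyran-1(3H)-one
Product: 6 (4aS,6S,7aS)-1-oxooctahydrocyclopenta[c]pyran-6-carbaldehyde
Conditions: Dess–Martin periodinane (1,1,1-triacetoxy-1,1-dihydro-1,2-benziodoxol-3(1H)-one), NaHCO3, CH2Cl2, 0 °C to rt
Reagents that add atoms: none
Why: Dess–Martin oxidation of the primary alcohol under bicarbonate buffering should give the aldehyde without enolising the adjacent C4 centre and without touching the lactone.

Step 4
Reactants: 6 (4aS,6S,7aS)-1-oxooctahydrocyclopenta[c]pyran-6-carbaldehyde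
Product: 7 (4aS,6S,7aS)-6-(1-hydroxyethyl)hexahydrocyclopenta[c]pyran-1(3H)-one (both carbinol epimers)
Conditions: MeTi(OiPr)3, THF, −78 to 0 °C
Reagents that add atoms: methyltitanium triisopropoxide, C[Ti](OC(C)C)(OC(C)C)OC(C)C
Why: 1,2-Addition of a weakly basic, aldehyde-selective organotitanium reagent spares the lactone and the epimerisable C4–H; the new carbinol centre is irrelevant because it is oxidised in the next step.

Step 5
Reactants: 7 (4aS,6S,7aS)-6-(1-hydroxyethyl)hexahydrocyclopenta[c]pyran-1(3H)-one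
Product: 8 (4aS,6S,7aS)-6-acetylhexahydrocyclopenta[c]pyran-1(3H)-one
Conditions: Dess–Martin periodinane, NaHCO3, CH2Cl2, 0 °C to rt
Reagents that add atoms: none
Why: Dess–Martin oxidation of the secondary alcohol gives the methyl ketone under non-epimerising conditions.

Step 6
Reactants: 9 5-bromo-2-methylpent-2-ene
Product: 10 (4-methylpent-3-en-1-yl)triphenylphosphonium bromide
Conditions: PPh3, MeCN, reflux
Reagents that add atoms: triphenylphosphine, c1ccc(cc1)P(c1ccccc1)c1ccccc1
Why: SN2 quaternisation of triphenylphosphine by the unhindered primary bromide gives the salt needed for the Wittig reaction.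

Step 7
Reactants: 8 (4aS,6S,7aS)-6-acetylhexahydrocyclopenta[c]pyran-1(3H)-one; 10 (4-methylpent-3-en-1-yl)triphenylphosphonium bromide
Product: 12 (4aS,6S,7aS)-6-[(2Z)-6-methylhepta-2,5-dien-2-yl]hexahydrocyclopenta[c]pyran-1(3H)-one, via phosphorus ylide 11 (not isolated)
Conditions: KN(SiMe3)2, THF, −78 °C; then 8, −78 °C to rt; purification on AgNO3-impregnated silica
Reagents that add atoms: none
Why: Wittig olefination with a salt-free non-stabilised ylide under kinetic control: for an α-branched methyl ketone the oxaphosphetane should place the ylide substituent cis to the bulkier cyclopentyl group, so the (Z)-trisubstituted alkene is expected as the main isomer, and the lactone is not attacked at low temperature.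

Step 8
Reactants: 12 (4aS,6S,7aS)-6-[(2Z)-6-methylhepta-2,5-dien-2-yl]hexahydrocyclopenta[c]pyran-1(3H)-one
Product: 14 (4aS,6S,7aR)-7a-hydroxy-6-[(2Z)-6-methylhepta-2,5-dien-2-yl]hexahydrocyclopenta[c]pyran-1(3H)-one, via potassium enolate 13 (not isolated)
Conditions: KN(SiMe3)2, THF, −78 °C; then 2-(phenylsulfonyl)-3-phenyloxaziridine, −78 °C; aqueous NH4Cl
Reagents that add atoms: 2-(phenylsulfonyl)-3-phenyloxaziridine, O=S(=O)(c1ccccc1)N1OC1c1ccccc1
Why: Electrophilic hydroxylation of the lactone enolate by an N-sulfonyloxaziridine (enolate oxidation): oxygen should enter the ring-fusion carbon C1 from the convex face, cis to H2, because only the cis-fused bicycle is accessible, which sets the tertiary carbinol with OH trans to the C2 arm.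

Step 9
Reactants: 14 (4aS,6S,7aR)-7a-hydroxy-6-[(2Z)-6-methylhepta-2,5-dien-2-yl]hexahydrocyclopenta[c]pyran-1(3H)-one
Product: 15 2-(2-hydroxyethyl)-1-(hydroxymethyl)-4-[(2Z)-6-methylhepta-2,5-dien-2-yl]cyclopentan-1-ol (C1, C2, C4 as in 30)
Conditions: LiAlH4, THF, 0 °C to rt
Reagents that add atoms: none
Why: Hydride reduction of the lactone releases the hydroxymethyl group on C1 and the 2-hydroxyethyl arm on C2 without affecting the isolated trisubstituted alkenes.

Step 10
Reactants: 15 2-(2-hydroxyethyl)-1-(hydroxymethyl)-4-[(2Z)-6-methylhepta-2,5-dien-2-yl]cyclopentan-1-ol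
Product: 16 2-{2,2-dimethyl-8-[(2Z)-6-methylhepta-2,5-dien-2-yl]-1,3-dioxaspiro[4.4]nonan-6-yl}ethan-1-ol
Conditions: 2,2-dimethoxypropane, camphorsulfonic acid (cat.), acetone, rt
Reagents that add atoms: 2,2-dimethoxypropane, COC(C)(C)OC
Why: Acid-catalysed transacetalisation: only the tertiary/primary 1,2-diol can form a five-membered dioxolane, so the remote primary alcohol stays free.

Step 11
Reactants: 16 2-{2,2-dimethyl-8-[(2Z)-6-methylhepta-2,5-dien-2-yl]-1,3-dioxaspiro[4.4]nonan-6-yl}ethan-1-ol
Product: 18 2-{2,2-dimethyl-8-[(2Z)-6-methylhepta-2,5-dien-2-yl]-1,3-dioxaspiro[4.4]nonan-6-yl}acetic acid, via aldehyde 17 (not isolated)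
Conditions: TEMPO (cat.), PhI(OAc)2, MeCN/aqueous pH 7 buffer, rt
Reagents that add atoms: water, O
Why: Nitroxyl-catalysed oxidation takes the primary alcohol through the aldehyde hydrate to the carboxylic acid and leaves the acetonide and the alkenes intact.

Step 12
Reactants: 18 2-{2,2-dimethyl-8-[(2Z)-6-methylhepta-2,5-dien-2-yl]-1,3-dioxaspiro[4.4]nonan-6-yl}acetic acid; 19 (2E)-but-2-en-1-ol
Product: 20 (2E)-but-2-en-1-yl 2-{2,2-dimethyl-8-[(2Z)-6-methylhepta-2,5-dien-2-yl]-1,3-dioxaspiro[4.4]nonan-6-yl}acetate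
Conditions: N-(3-dimethylaminopropyl)-N'-ethylcarbodiimide hydrochloride, 4-(dimethylamino)pyridine (cat.), CH2Cl2, 0 °C to rt
Reagents that add atoms: none
Why: Carbodiimide-mediated (Steglich) esterification couples the acid with the allylic alcohol under neutral conditions that keep the E geometry of the crotyl unit.

Step 13
Reactants: 20 (2E)-but-2-en-1-yl 2-{2,2-dimethyl-8-[(2Z)-6-methylhepta-2,5-dien-2-yl]-1,3-dioxaspiro[4.4]nonan-6-yl}acetate
Product: 23 (2S,3R)-2-{2,2-dimethyl-8-[(2Z)-6-methylhepta-2,5-dien-2-yl]-1,3-dioxaspiro[4.4]nonan-6-yl}-3-methylpent-4-enoic acid, via silyl ketene acetal 21 (not isolated), via trimethylsilyl ester 22 (not isolated)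
Conditions: LiN(iPr)2, Me3SiCl, THF, −78 °C, then rt to 60 °C; aqueous work-up at pH 4–5
Reagents that add atoms: none
Why: Ireland–Claisen rearrangement: kinetic deprotonation in THF gives the ketene acetal with C2 cis to the crotyloxy group, the chair transition state with the E-crotyl unit gives the anti (2S,3R) acid (the cis C1'/C5' relation of ring B), and the crotyl terminus should bond to the face anti to quaternary C1 while C2–H eclipses the ketene acetal (allylic 1,3-strain), which sets C1' and C5' relative to ring A.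

Step 14
Reactants: 23 (2S,3R)-2-{2,2-dimethyl-8-[(2Z)-6-methylhepta-2,5-dien-2-yl]-1,3-dioxaspiro[4.4]nonan-6-yl}-3-methylpent-4-enoic acid
Product: 25 (2S,3R)-2-{2,2-dimethyl-8-[(2Z)-6-methylhepta-2,5-dien-2-yl]-1,3-dioxaspiro[4.4]nonan-6-yl}-N-methoxy-N,3-dimethylpent-4-enamide, via acyl imidazole 24 (not isolated)
Conditions: 1,1'-carbonyldiimidazole, CH2Cl2, rt; then MeNH(OMe)·HCl, rt
Reagents that add atoms: N,O-dimethylhydroxylamine hydrochloride, CNOC.Cl
Why: Amide formation through the acyl imidazole gives the N-methoxy-N-methylamide without strong base, so the α-stereocentre C1' is not epimerised.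

Step 15
Reactants: 25 (2S,3R)-2-{2,2-dimethyl-8-[(2Z)-6-methylhepta-2,5-dien-2-yl]-1,3-dioxaspiro[4.4]nonan-6-yl}-N-methoxy-N,3-dimethylpent-4-enamide
Product: 26 (4S,5R)-4-{2,2-dimethyl-8-[(2Z)-6-methylhepta-2,5-dien-2-yl]-1,3-dioxaspiro[4.4]nonan-6-yl}-5-methylhepta-1,6-dien-3-one
Conditions: CH2=CHMgBr, THF, −78 to 0 °C; quench into cold aqueous NH4Cl
Reagents that add atoms: vinylmagnesium bromide, C=C[Mg]Br
Why: Addition of the vinyl Grignard reagent to the N-methoxy-N-methylamide stops at the chelated tetrahedral intermediate (ketone synthesis), so the vinyl ketone is released only on the cold quench, without over-addition.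

Step 16
Reactants: 26 (4S,5R)-4-{2,2-dimethyl-8-[(2Z)-6-methylhepta-2,5-dien-2-yl]-1,3-dioxaspiro[4.4]nonan-6-yl}-5-methylhepta-1,6-dien-3-one
Product: 27 (4R,5S)-5-{2,2-dimethyl-8-[(2Z)-6-methylhepta-2,5-dien-2-yl]-1,3-dioxaspiro[4.4]nonan-6-yl}-4-methylcyclopent-2-en-1-one
Conditions: second-generation Grubbs catalyst RuCl2(PCy3)(H2IMes)(=CHPh) (5 mol %), CH2Cl2, 40 °C
Reagents that add atoms: none
Why: Ring-closing olefin metathesis between the vinyl ketone and the terminal vinyl group closes the five-membered enone (ring B) with loss of ethene under neutral conditions that preserve the cis C1'/C5' relation; the trisubstituted side-chain alkenes should not compete.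

Step 17
Reactants: 27 (4R,5S)-5-{2,2-dimethyl-8-[(2Z)-6-methylhepta-2,5-dien-2-yl]-1,3-dioxaspiro[4.4]nonan-6-yl}-4-methylcyclopent-2-en-1-one
Product: 28 (4R,5S)-5-{2-hydroxy-2-(hydroxymethyl)-4-[(2Z)-6-methylhepta-2,5-dien-2-yl]cyclopentyl}-4-methylcyclopent-2-en-1-one (ring A as in 30)
Conditions: AcOH/THF/H2O, 40 °C
Reagents that add atoms: none
Why: Mild acid hydrolysis of the acetonide frees the tertiary/primary diol; the enone and the skipped diene tolerate dilute acetic acid.

Step 18
Reactants: 28 (4R,5S)-5-{2-hydroxy-2-(hydroxymethyl)-4-[(2Z)-6-methylhepta-2,5-dien-2-yl]cyclopentyl}-4-methylcyclopent-2-en-1-one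
Product: 29 [(1R,2S,4S)-1-hydroxy-4-[(2Z)-6-methylhepta-2,5-dien-2-yl]-2-[(1S,5R)-5-methyl-2-oxocyclopent-3-en-1-yl]cyclopentyl]methyl acetate
Conditions: Ac2O, pyridine, CH2Cl2, 0 °C
Reagents that add atoms: acetic anhydride, CC(=O)OC(C)=O
Why: Acylation with acetic anhydride and pyridine is selective for the primary hydroxyl, the tertiary hydroxyl on C1 being unreactive under these conditions.

Step 19
Reactants: 29 [(1R,2S,4S)-1-hydroxy-4-[(2Z)-6-methylhepta-2,5-dien-2-yl]-2-[(1S,5R)-5-methyl-2-oxocyclopent-3-en-1-yl]cyclopentyl]methyl acetate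
Product: 30 [(1R,2S,4S)-1-hydroxy-4-[(2Z,4E)-6-hydroperoxy-6-methylhepta-2,4-dien-2-yl]-2-[(1S,5R)-5-methyl-2-oxocyclopent-3-en-1-yl]cyclopentyl]methyl acetate (CNP0204569.1)
Conditions: O2, tetraphenylporphyrin (cat.), visible light, CH2Cl2, −20 °C, stopped at partial conversion
Reagents that add atoms: dioxygen, O=O
Why: Schenck ene reaction of singlet oxygen with the terminal trisubstituted alkene: oxygen adds to C6'' with abstraction of a doubly allylic C4'' hydrogen, giving the tertiary hydroperoxide and the new 4E alkene, while the more hindered ring-proximal alkene and the electron-poor enone should react more slowly.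

**Compound list**

1 | 5,6-dihydro-2H-pyran-2-one | O=C1C=CCCO1 | starting material
2 | 2-[(trimethylsilyl)methyl]prop-2-en-1-yl acetate | CC(=O)OCC(=C)C[Si](C)(C)C | starting material
3 | (4aS,7aS)-6-methylidenehexahydrocyclopenta[c]pyran-1(3H)-one (cis-fused; ring-fusion carbons are C1 and C2 of ring A) | O=C3[C@H]1CC(=C)C[C@H]1CCO3 | intermediate
4 | 9-{[(4aS,7aS)-1-oxooctahydrocyclopenta[c]pyran-6-yl]methyl}-9-borabicyclo[3.3.1]nonane (CH2B cis to the lactone ring) | O=C3[C@H]1C[C@@H](CB2C4CCCC2CCC4)C[C@H]1CCO3 | intermediate (not isolated)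
5 | (4aS,6S,7aS)-6-(hydroxymethyl)hexahydrocyclopenta[c]pyran-1(3H)-one | O=C3[C@H]1C[C@@H](CO)C[C@H]1CCO3 | intermediate
6 | (4aS,6S,7aS)-1-oxooctahydrocyclopenta[c]pyran-6-carbaldehyde | O=C3[C@H]1C[C@@H](C=O)C[C@H]1CCO3 | intermediate
7 | (4aS,6S,7aS)-6-(1-hydroxyethyl)hexahydrocyclopenta[c]pyran-1(3H)-one (both carbinol epimers) | O=C3[C@H]1C[C@@H](C(C)O)C[C@H]1CCO3 | intermediate
8 | (4aS,6S,7aS)-6-acetylhexahydrocyclopenta[c]pyran-1(3H)-one | O=C3[C@H]1C[C@@H](C(C)=O)C[C@H]1CCO3 | intermediate
9 | 5-bromo-2-methylpent-2-ene | CC(C)=CCCBr | starting material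
10 | (4-methylpent-3-en-1-yl)triphenylphosphonium bromide | CC(C)=CCC[P+](c1ccccc1)(c1ccccc1)c1ccccc1.[Br-] | intermediate
11 | (4-methylpent-3-en-1-ylidene)triphenylphosphorane | CC(C)=CCC=P(c1ccccc1)(c1ccccc1)c1ccccc1 | intermediate (not isolated)
12 | (4aS,6S,7aS)-6-[(2Z)-6-methylhepta-2,5-dien-2-yl]hexahydrocyclopenta[c]pyran-1(3H)-one | O=C3[C@H]1C[C@@H](/C(C)=C\CC=C(C)C)C[C@H]1CCO3 | intermediate
13 | potassium enolate of lactone 12 | [K+].[O-]C3=C1C[C@@H](/C(C)=C\CC=C(C)C)C[C@H]1CCO3 | intermediate (not isolated)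
14 | (4aS,6S,7aR)-7a-hydroxy-6-[(2Z)-6-methylhepta-2,5-dien-2-yl]hexahydrocyclopenta[c]pyran-1(3H)-one | O=C3[C@@]1(O)C[C@@H](/C(C)=C\CC=C(C)C)C[C@H]1CCO3 | intermediate
15 | 2-(2-hydroxyethyl)-1-(hydroxymethyl)-4-[(2Z)-6-methylhepta-2,5-dien-2-yl]cyclopentan-1-ol (C1, C2, C4 as in 30) | OC[C@@]1(O)C[C@@H](/C(C)=C\CC=C(C)C)C[C@H]1CCO | intermediate
16 | 2-{2,2-dimethyl-8-[(2Z)-6-methylhepta-2,5-dien-2-yl]-1,3-dioxaspiro[4.4]nonan-6-yl}ethan-1-ol (ring A as in 30) | CC1(C)OC[C@@]2(O1)C[C@@H](/C(C)=C\CC=C(C)C)C[C@H]2CCO | intermediate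
17 | 2-{2,2-dimethyl-8-[(2Z)-6-methylhepta-2,5-dien-2-yl]-1,3-dioxaspiro[4.4]nonan-6-yl}acetaldehyde | CC1(C)OC[C@@]2(O1)C[C@@H](/C(C)=C\CC=C(C)C)C[C@H]2CC=O | intermediate (not isolated)
18 | 2-{2,2-dimethyl-8-[(2Z)-6-methylhepta-2,5-dien-2-yl]-1,3-dioxaspiro[4.4]nonan-6-yl}acetic acid | CC1(C)OC[C@@]2(O1)C[C@@H](/C(C)=C\CC=C(C)C)C[C@H]2CC(=O)O | intermediate
19 | (2E)-but-2-en-1-ol | C/C=C/CO | starting material
20 | (2E)-but-2-en-1-yl ester of acid 18 | CC1(C)OC[C@@]2(O1)C[C@@H](/C(C)=C\CC=C(C)C)C[C@H]2CC(=O)OC/C=C/C | intermediate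
21 | trimethylsilyl ketene acetal of 20 (ring carbon C2 cis to the butenyloxy group) | CC1(C)OC[C@@]2(O1)C[C@@H](/C(C)=C\CC=C(C)C)C[C@H]2/C=C(\OC/C=C/C)O[Si](C)(C)C | intermediate (not isolated)
22 | trimethylsilyl ester of acid 23 | CC1(C)OC[C@@]2(O1)C[C@@H](/C(C)=C\CC=C(C)C)C[C@H]2[C@@H](C(=O)O[Si](C)(C)C)[C@H](C)C=C | intermediate (not isolated)
23 | (2S,3R)-2-{2,2-dimethyl-8-[(2Z)-6-methylhepta-2,5-dien-2-yl]-1,3-dioxaspiro[4.4]nonan-6-yl}-3-methylpent-4-enoic acid | CC1(C)OC[C@@]2(O1)C[C@@H](/C(C)=C\CC=C(C)C)C[C@H]2[C@@H](C(=O)O)[C@H](C)C=C | intermediate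
24 | acyl imidazole of acid 23 | CC1(C)OC[C@@]2(O1)C[C@@H](/C(C)=C\CC=C(C)C)C[C@H]2[C@@H](C(=O)n1ccnc1)[C@H](C)C=C | intermediate (not isolated)
25 | N-methoxy-N-methylamide of acid 23 | CC1(C)OC[C@@]2(O1)C[C@@H](/C(C)=C\CC=C(C)C)C[C@H]2[C@@H](C(=O)N(C)OC)[C@H](C)C=C | intermediate
26 | (4S,5R)-4-{2,2-dimethyl-8-[(2Z)-6-methylhepta-2,5-dien-2-yl]-1,3-dioxaspiro[4.4]nonan-6-yl}-5-methylhepta-1,6-dien-3-one | CC1(C)OC[C@@]2(O1)C[C@@H](/C(C)=C\CC=C(C)C)C[C@H]2[C@@H](C(=O)C=C)[C@H](C)C=C | intermediate
27 | (4R,5S)-5-{2,2-dimethyl-8-[(2Z)-6-methylhepta-2,5-dien-2-yl]-1,3-dioxaspiro[4.4]nonan-6-yl}-4-methylcyclopent-2-en-1-one | CC1(C)OC[C@@]2(O1)C[C@@H](/C(C)=C\CC=C(C)C)C[C@H]2[C@H]1C(=O)C=C[C@H]1C | intermediate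
28 | (4R,5S)-5-{2-hydroxy-2-(hydroxymethyl)-4-[(2Z)-6-methylhepta-2,5-dien-2-yl]cyclopentyl}-4-methylcyclopent-2-en-1-one (ring A as in 30) | OC[C@@]1(O)C[C@@H](/C(C)=C\CC=C(C)C)C[C@H]1[C@H]1C(=O)C=C[C@H]1C | intermediate
29 | [(1R,2S,4S)-1-hydroxy-4-[(2Z)-6-methylhepta-2,5-dien-2-yl]-2-[(1S,5R)-5-methyl-2-oxocyclopent-3-en-1-yl]cyclopentyl]methyl acetate | CC(=O)OC[C@@]1(O)C[C@@H](/C(C)=C\CC=C(C)C)C[C@H]1[C@H]1C(=O)C=C[C@H]1C | intermediate
30 | [(1R,2S,4S)-1-hydroxy-4-[(2Z,4E)-6-hydroperoxy-6-methylhepta-2,4-dien-2-yl]-2-[(1S,5R)-5-methyl-2-oxocyclopent-3-en-1-yl]cyclopentyl]methyl acetate | CC(=O)OC[C@@]1(O)C[C@@H](/C(C)=C\C=C\C(C)(C)OO)C[C@H]1[C@H]1C(=O)C=C[C@H]1C | target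

**Step count and risks**

Total step count: 19. Longest linear sequence: 18 steps (steps 1–5 and 7–19, from 1 to 30).

The three steps most likely to fail:

Step 1. The enantioface discrimination on a cyclic Z-enoate may be insufficient, and conjugate addition may be slow. The fallback replaces catalyst control by resolution. Starting again from 1 and 2, the cycloaddition is run with an achiral catalyst (Pd(OAc)2, P(OiPr)3, THF, reflux) to give the racemic cis-fused lactone F1. Aminolysis with (S)-1-phenylethylamine (neat, 80 °C) gives two diastereomeric hydroxy amides, N-[(1S)-1-phenylethyl] (1S,2S)-2-(2-hydroxyethyl)-4-methylidenecyclopentane-1-carboxamide F2 and its (1R,2R)-ring diastereomer F3, which are separated by crystallisation or chromatography. Acid-induced relactonisation of F2 (p-toluenesulfonic acid, toluene, reflux) returns enantiopure 3, where the route is rejoined.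

Step 7. The E alkene may form in a significant amount, and the basic ylide may epimerise C4 through enolisation of the ketone. The fallback is a Horner–Wittig sequence with separation at the adduct stage, setting out from 8 and 10. Salt 10 is hydrolysed (aqueous NaOH, heat) to diphenyl(4-methylpent-3-en-1-yl)phosphine oxide F4. Its α-lithio derivative (n-C4H9Li, THF, −78 °C) adds to ketone 8 to give β-hydroxy phosphine oxides, from which the diastereomer F5 (or its bis-epimer at the two new centres, which behaves in the same way) is separated by chromatography. Stereospecific syn elimination (NaH, DMF, rt) should convert it into geometrically pure 12, where the route is rejoined.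

Step 19. Singlet oxygen may attack the C2''=C3'' alkene or abstract a methyl hydrogen to give the secondary hydroperoxide, so that the wanted regioisomer becomes a minor product. The fallback sets out from 29 and reaches 30 by a radical chain under kinetic control instead of the pericyclic ene reaction: O2, N-hydroxyphthalimide (cat.), 2,2'-azobis(4-methoxy-2,4-dimethylvaleronitrile) as initiator, MeCN, 30 °C, low conversion. The phthalimide-N-oxyl radical should abstract only the weak doubly allylic C4''–H; the pentadienyl radical is trapped by O2 at the less hindered tertiary terminus C6'', and fast hydrogen-atom transfer gives 30 with the C2''=C3'' geometry retained. This fallback makes no compound outside the list (F0).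

Further compounds
F1 | step 1 | racemic cis-fused lactone (3 together with its enantiomer; the enantiomer is shown) | O=C3[C@@H]1CC(=C)C[C@@H]1CCO3
F2 | step 1 | N-[(1S)-1-phenylethyl] (1S,2S)-2-(2-hydroxyethyl)-4-methylidenecyclopentane-1-carboxamide | C[C@H](NC(=O)[C@H]1CC(=C)C[C@H]1CCO)c1ccccc1
F3 | step 1 | N-[(1S)-1-phenylethyl] (1R,2R)-2-(2-hydroxyethyl)-4-methylidenecyclopentane-1-carboxamide | C[C@H](NC(=O)[C@@H]1CC(=C)C[C@@H]1CCO)c1ccccc1
F4 | step 7 | diphenyl(4-methylpent-3-en-1-yl)phosphine oxide | CC(C)=CCCP(=O)(c1ccccc1)c1ccccc1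
F5 | step 7 | β-hydroxy phosphine oxide adduct of 8 (diastereomer whose syn elimination gives the Z alkene) | O=C3[C@H]1C[C@@H]([C@](C)(O)[C@@H](CC=C(C)C)P(=O)(c2ccccc2)c2ccccc2)C[C@H]1CCO3
F0 | step 19 | none | none
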